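**Retrosynthetic overview**
- Target ⇐ cleavage of two phenolic silyl ethers from the bis-silylated (S)-β-acetoxy ketone (last step, near-neutral).
- (S)-β-Acetoxy ketone ⇐ enantioselective hydrogenation of the C=C bond of the (E)-β-acetoxy enone (the new step; it sets the only stereocentre with the acetate already in place).
- β-Acetoxy enone ⇐ O-acetylation of the symmetric 1,3-diketone; diketone ⇐ bis-O-silylation of tetrahydrocurcumin, which supplies every carbon except the acetyl group.
- No ring is formed in the route; both 4-hydroxy-3-methoxyphenyl rings come intact from the starting material.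

Assumption: the SMILES is read as (S) at the acetoxy-bearing carbon, and tetrahydrocurcumin (1) is bought as a catalogue chemical.

**Step 1**
Reactants: 1 tetrahydrocurcumin, 1,7-bis(4-hydroxy-3-methoxyphenyl)heptane-3,5-dione
Product: 2 1,7-bis[4-(tert-butyldimethylsilyloxy)-3-methoxyphenyl]heptane-3,5-dione
Conditions: TBSCl (2.3 equiv), imidazole (5 equiv), DMF, 0 °C to rt; aqueous NH4Cl work-up
Reagents that add atoms: tert-butyldimethylsilyl chloride, CC(C)(C)[Si](C)(C)Cl
Why: Standard silyl ether protection of phenols, which react much faster than the hydrogen-bonded enol of the diketone; the aryl silyl ethers survive acylation and hydrogenation and later leave under near-neutral fluoride (no stereocentre involved).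

**Step 2**
Reactants: 2 1,7-bis[4-(tert-butyldimethylsilyloxy)-3-methoxyphenyl]heptane-3,5-dione
Product: 3 (E)-1,7-bis[4-(tert-butyldimethylsilyloxy)-3-methoxyphenyl]-5-oxohept-3-en-3-yl acetate
Conditions: AcCl (1.3 equiv), Et3N (1.6 equiv), CH2Cl2, −40 to 0 °C; cold aqueous NaHCO3 work-up, chromatography on neutral silica
Reagents that add atoms: acetyl chloride, CC(Cl)=O
Why: Enol ester formation by O-acylation of the non-chelated triethylammonium enolate, which reacts through its extended form to give the (E)-enol acetate (acetoxy trans to the ketone); 2 is symmetric, so only one constitutional isomer can form.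

**Step 3**
Reactants: 3 (E)-1,7-bis[4-(tert-butyldimethylsilyloxy)-3-methoxyphenyl]-5-oxohept-3-en-3-yl acetate
Product: 4 (3S)-1,7-bis[4-(tert-butyldimethylsilyloxy)-3-methoxyphenyl]-5-oxoheptan-3-yl acetate
Conditions: [Rh(cod)(Me-DuPhos)]BF4 (2 mol%, using the enantiomer that gives the (3S) product; cod = cycloocta-1,5-diene, Me-DuPhos = 1,2-bis(2,5-dimethylphospholan-1-yl)benzene), H2 (10 bar), CH2Cl2, 25 °C, 16 h
Reagents that add atoms: none
Why: Proposed new method: enantioselective hydrogenation of an acyclic β-acetoxy enone (the O-acetyl enol of a 1,3-diketone), a substrate class for which this reaction has not been shown; the C=C bond and the acetyl C=O chelate cationic monovalent rhodium as in enamide hydrogenation, H2 adds to give a trivalent rhodium dihydride, hydride goes to the carbon next to the ketone and rhodium sits on the acetoxy-bearing carbon in a five-membered chelate (so no β-acetoxy elimination is open), and C–H reductive elimination releases the product; the C2-symmetric phospholane quadrants of the chosen ligand enantiomer direct hydrogen to the Re face of the acetoxy-bearing carbon (OAc > C-4 > C-2), giving (S); closest known reaction type is the rhodium–bisphosphine asymmetric hydrogenation of enol acetates, β-acyloxy acrylates and β-acylamino enones.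

**Step 4**
Reactants: 4 (3S)-1,7-bis[4-(tert-butyldimethylsilyloxy)-3-methoxyphenyl]-5-oxoheptan-3-yl acetate
Product: 5 (3S)-1,7-bis(4-hydroxy-3-methoxyphenyl)-5-oxoheptan-3-yl acetate, identical with (5S)-5-acetoxy-1,7-bis(4-hydroxy-3-methoxyphenyl)heptan-3-one
Conditions: KHF2 (3 equiv), MeOH, rt, 1–3 h
Reagents that add atoms: none
Why: Fluoride-driven cleavage of aryl silyl ethers (Si–F bond formation); weakly acidic bifluoride removes phenolic TBS groups at room temperature without enolising the ketone, so acetic acid is not eliminated and the stereocentre, which is β to the ketone, is untouched.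

**Compound list**
1 | tetrahydrocurcumin, 1,7-bis(4-hydroxy-3-methoxyphenyl)heptane-3,5-dione | COc1cc(CCC(=O)CC(=O)CCc2ccc(O)c(OC)c2)ccc1O | starting material
2 | 1,7-bis[4-(tert-butyldimethylsilyloxy)-3-methoxyphenyl]heptane-3,5-dione | COc1cc(CCC(=O)CC(=O)CCc2ccc(O[Si](C)(C)C(C)(C)C)c(OC)c2)ccc1O[Si](C)(C)C(C)(C)C | intermediate
3 | (E)-1,7-bis[4-(tert-butyldimethylsilyloxy)-3-methoxyphenyl]-5-oxohept-3-en-3-yl acetate | CC(=O)O/C(CCc1ccc(O[Si](C)(C)C(C)(C)C)c(OC)c1)=C/C(=O)CCc1ccc(O[Si](C)(C)C(C)(C)C)c(OC)c1 | intermediate
4 | (3S)-1,7-bis[4-(tert-butyldimethylsilyloxy)-3-methoxyphenyl]-5-oxoheptan-3-yl acetate | COc1cc(CCC(=O)C[C@H](CCc2ccc(O[Si](C)(C)C(C)(C)C)c(OC)c2)OC(C)=O)ccc1O[Si](C)(C)C(C)(C)C | intermediate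
5 | (3S)-1,7-bis(4-hydroxy-3-methoxyphenyl)-5-oxoheptan-3-yl acetate | COc1cc(CCC(=O)C[C@H](CCc2ccc(O)c(OC)c2)OC(C)=O)ccc1O | target

**Step count and risks**
Total step count: 4. Longest linear sequence: 4 steps (1 → 2 → 3 → 4 → 5).

The three steps most likely to fail:

Step 3 (the proposed new hydrogenation). The trisubstituted push–pull alkene may react slowly, the ligand enantiomer that gives 4 has to be chosen by trial, and C–O hydrogenolysis is conceivable. The fallback uses known chemistry only, sets out from 2 and comes back at 4. Diketone 2 is reduced by Noyori asymmetric hydrogenation ([RuCl(p-cymene)((S)-BINAP)]Cl 1 mol%, a divalent ruthenium precatalyst, H2 50 bar, MeOH, 50 °C) to the C2-symmetric anti diol (3S,5S)-1,7-bis[4-(tert-butyldimethylsilyloxy)-3-methoxyphenyl]heptane-3,5-diol F1. Its two hydroxyl groups are homotopic, so mono-acetylation (Ac2O 1.0 equiv, pyridine, CH2Cl2, 0 °C, recovered diol recycled) gives one compound, (3S,5S)-1,7-bis[4-(tert-butyldimethylsilyloxy)-3-methoxyphenyl]-5-hydroxyheptan-3-yl acetate F2. Oxidation of the remaining alcohol with Dess–Martin periodinane and NaHCO3 in CH2Cl2 gives 4. This material of known configuration also serves as the reference for checking the sense of the new step.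

Step 2 (enol acetylation). C-acylation to the triketone, E/Z mixtures and hydrolysis of the vinylogous anhydride are the dangers. The fallback sets out from 2 and comes back at 3, and it reverses the polarity of the C–O bond formation so that C-acylation cannot occur. Diketone 2 is converted with Ph3PCl2 and Et3N in CH2Cl2 at 0 °C into the β-chloro enone 5-chloro-1,7-bis[4-(tert-butyldimethylsilyloxy)-3-methoxyphenyl]hept-4-en-3-one (E/Z mixture) F3. Addition–elimination with Bu4NOAc in MeCN at 0 °C to rt then gives 3; reversible acetate addition should equilibrate the product to the more stable (E)-isomer.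

Step 4 (desilylation next to a β-acetoxy ketone). Loss of acetic acid to the enone is the danger. The fallback sets out from 1 and comes back at 5, and it replaces silyl protection by acetate protection with an enzymatic end game; it relies on the step 3 hydrogenation working. Compound 1 is peracetylated (AcCl 3.6 equiv, Et3N 4 equiv, CH2Cl2, −40 to 0 °C) to (E)-1,7-bis(4-acetoxy-3-methoxyphenyl)-5-oxohept-3-en-3-yl acetate F4. Hydrogenation under the conditions of step 3 gives (3S)-1,7-bis(4-acetoxy-3-methoxyphenyl)-5-oxoheptan-3-yl acetate F5. The two aryl acetates are then removed by alcoholysis with immobilised Candida antarctica lipase B and n-BuOH in MTBE at 30 °C to give 5. The secondary acetate, flanked by two chains larger than ethyl, should not be accepted by the enzyme.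

**Further compounds**
F1 | step 3 | (3S,5S)-1,7-bis[4-(tert-butyldimethylsilyloxy)-3-methoxyphenyl]heptane-3,5-diol | COc1cc(CC[C@H](O)C[C@H](CCc2ccc(O[Si](C)(C)C(C)(C)C)c(OC)c2)O)ccc1O[Si](C)(C)C(C)(C)C
F2 | step 3 | (3S,5S)-1,7-bis[4-(tert-butyldimethylsilyloxy)-3-methoxyphenyl]-5-hydroxyheptan-3-yl acetate | COc1cc(CC[C@H](O)C[C@H](CCc2ccc(O[Si](C)(C)C(C)(C)C)c(OC)c2)OC(C)=O)ccc1O[Si](C)(C)C(C)(C)C
F3 | step 2 | 5-chloro-1,7-bis[4-(tert-butyldimethylsilyloxy)-3-methoxyphenyl]hept-4-en-3-one (E/Z mixture) | COc1cc(CCC(Cl)=CC(=O)CCc2ccc(O[Si](C)(C)C(C)(C)C)c(OC)c2)ccc1O[Si](C)(C)C(C)(C)C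
F4 | step 4 | (E)-1,7-bis(4-acetoxy-3-methoxyphenyl)-5-oxohept-3-en-3-yl acetate | CC(=O)O/C(CCc1ccc(OC(C)=O)c(OC)c1)=C/C(=O)CCc1ccc(OC(C)=O)c(OC)c1
F5 | step 4 | (3S)-1,7-bis(4-acetoxy-3-methoxyphenyl)-5-oxoheptan-3-yl acetate | COc1cc(CCC(=O)C[C@H](CCc2ccc(OC(C)=O)c(OC)c2)OC(C)=O)ccc1OC(C)=O
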